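(The earlier runs and the new flask are calculated for substances that don't exist; scatter was added.)

A small charge, 10 mM of D under 12 mM of J, is the flask asked about. It has been followed as the north-east run, and the south-west run beside it held twice the D.

| flask | D | J | remark | time |
|---|---|---|---|---|
| north-east | 10 mM | 12 mM | the very flask that is asked about, followed so far |  |
| south-west | 20 mM | 12 mM | run made earlier |  |
| flask | 10 mM | 12.0 mM |  | 8.0 min |

| run | time / min | D / % | L / % |
|---|---|---|---|
| north-east | 0.667 | 51 | 40 |
| north-east | 1.33 | 35 | 51 |
| north-east | 2.00 | 28 | 55 |
| north-east | 2.50 | 25 | 61 |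
| north-east | 3.00 | 20 | 61 |
| south-west | 0.667 | 58 | 35 |
| south-west | 1.33 | 51 | 47 |
| south-west | 2.00 | 48 | 43 |
| south-west | 2.50 | 46 | 48 |
| south-west | 3.00 | 45 | 45 |

(scatter of a reading: 1.5 percentage points)

- what is said of L includes X
- X is a solid; its amount is given per volume of the solution
- steps that have been proposed: X <-> L; J + Z -> E + Q; D + J -> L + Q; J + L -> Z + Q

1. amount of D at 8.0 min, in percent of the D charged
2. amount of L at 8.0 min, in percent of the D charged
3. amount of Z at 8.0 min, in percent of the D charged
4. amount of E at 8.0 min, in percent of the D charged

Each D lost takes one J, and each L that goes on takes another, so the north-east rest (D charged minus D and L, read as Z) counts J spent. Between the start and the first north-east reading the mean J is 9.10 mM, and D falls to 51%. That gives 0.521 min: the pseudo-first-order half-life of D at the charged J. Since the step is first order in J, the half-life at a later moment is this time divided by the fraction of J left.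

That is the first rung, short against the 8.0 min asked. On the next rung L takes J, and by 3.00 min the north-east rest has reached 19.0% of the D charged. The fraction of J left there reads as 17.5%, so the half-life of D has stretched to about 2.98 min. The last rung shows in the south-west run, where J is the limiting reagent: D reads 48% at 2.00 min and 45% at 3.00 min. The reckoning here commits to a stall in the asked flask with D above zero, because the north-east J left at the last reading, 2.10 mM, is about the D left, 2.00 mM, and L takes a share of that J.

The forecast gives D 11%, L 65%, Z 21% and E 3%, on this ground: “Both D and Z then compete for the small remaining J.”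

The flask at 8.0 min holds D 13.5%, L 58.3%, Z 25.4% and E 2.80%, so L stands 6.7 percentage points below the forecast.

    X ⇌ L, rate k1*(cs1 - [L]) while solid is left; crystals form when [L] > cs1 (solubility = 4.40 mM, k = 0.804 s⁻¹)
    J + Z → E + Q (k = 0.231 L mol⁻¹ s⁻¹)
    D + J → L + Q (k = 1.88 L mol⁻¹ s⁻¹)
    J + L → Z + Q (k = 0.703 L mol⁻¹ s⁻¹)

In the asked flask the half-life of D by the step D + J is 0.85 min at 0.542 min, short against the 8.0 min, and 25 min at 8.00 min, long against it, with J at 2.07% of its charge, where the carried half-life gives 25.2 min. In the neighbour flask read at 2.0 min, J is still at 24.1% of its charge, the carried half-life gives 2.16 min, and D stands at 26.8%.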